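Ring A (C1–C5 and C10, terpenoid numbering: C4 = CMe2, C10 = C–CH3) is disconnected to a 1,2,2-trimethylcyclopentyl carbinol, because quaternary C4 and C10 flanking methine C5 are the footprint of a 1,2-shift. Ionising the carbinol triflate moves C4 from C10 to C5 (cyclopentane to cyclohexane, inversion at C5); the C10 cation is captured by a pendant (E)-alkene, closing ring B and leaving the C7=C8 bond. One catalyst-set carbinol thus dictates C5, C10 and C9 in one operation, and the cyclopentane quaternary centre, erased in the cation, may be racemic. Crotylboration, cross-metathesis, sulfation and hydroquinone unmasking complete the side chain.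

Key step: step 6

Remark: the target is drawn as the free hydrogen sulfate, so the sulfate is carried as its sodium salt and the acid is liberated in the last operation; decalin atoms are labelled C1–C10 in the terpenoid way (C4 = CMe2, C5 and C10 = ring fusion, C8 = C(CH3)=, C9 = carbon bearing the side chain).

Step 1
Reactants: 1 1-(2-methylcyclopent-1-en-1-yl)ethan-1-one
Product: 3 1-(1,2,2-trimethylcyclopentyl)ethan-1-one (racemic), via lithium enolate 2 (not isolated)
Conditions: Me2CuLi (from MeLi and CuI), Et2O, 0 °C; then MeI, HMPA, THF, 0 °C to rt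
Reagents that add atoms: lithium dimethylcuprate [Li+].C[Cu-]C; iodomethane CI
Why: Gilman conjugate addition to the β,β-disubstituted enone completes the future gem-dimethyl carbon and releases a regiodefined enolate whose C-methylation (conjugate addition–enolate alkylation) creates the adjacent quaternary carbon, formed as the racemate on purpose because this centre is erased in step 6.

Step 2
Reactants: 3 1-(1,2,2-trimethylcyclopentyl)ethan-1-one (racemic)
Product: 5 1-(1,2,2-trimethylcyclopentyl)pent-4-yn-1-one (racemic), via lithium enolate 4 (not isolated)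
Conditions: LiN(i-Pr)2, THF, −78 °C; then propargyl bromide, −78 to 0 °C
Reagents that add atoms: propargyl bromide C#CCBr
Why: Deprotonation can only occur at the methyl group because the other α-carbon is quaternary, and SN2 alkylation of the lithium enolate by the propargylic bromide (ketone enolate alkylation) should give the γ,δ-acetylenic ketone.

Step 3
Reactants: 5 1-(1,2,2-trimethylcyclopentyl)pent-4-yn-1-one (racemic)
Product: 6 (1R)-1-(1,2,2-trimethylcyclopentyl)pent-4-yn-1-ol (both epimers at the ring quaternary carbon)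
Conditions: (S)-Me-CBS oxazaborolidine (20 mol %), catecholborane, toluene, −78 to −20 °C; aq. NaOH work-up
Reagents that add atoms: none
Why: Corey–Bakshi–Shibata reduction differentiates the tert-alkyl from the primary alkyl side of the ketone, so the (S)-catalyst is expected to give the (R)-carbinol from both enantiomers of 5, while catecholborane leaves the alkyne untouched at this temperature.

Step 4
Reactants: 6 (1R)-1-(1,2,2-trimethylcyclopentyl)pent-4-yn-1-ol
Product: 8 (3E,7R)-4-methyl-7-(1,2,2-trimethylcyclopentyl)hept-3-ene-1,7-diol, via alkenylalane 7 (not isolated)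
Conditions: Me3Al (3 equiv), Cp2ZrCl2 (0.25 equiv), CH2Cl2, 0 °C to rt; then n-BuLi, THF/hexane, −78 °C; ethylene oxide, −78 °C to rt
Reagents that add atoms: trimethylaluminium C[Al](C)C; ethylene oxide C1CO1
Why: Negishi zirconium-catalysed methylalumination adds CH3 and Al syn across the terminal alkyne with CH3 on the internal carbon, and the derived alanate opens ethylene oxide with retention at the alkenyl carbon, which fixes the (E)-trisubstituted alkene that later defines C9.

Step 5
Reactants: 8 (3E,7R)-4-methyl-7-(1,2,2-trimethylcyclopentyl)hept-3-ene-1,7-diol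
Product: 9 (3E,7R)-7-hydroxy-4-methyl-7-(1,2,2-trimethylcyclopentyl)hept-3-en-1-yl 4-methylbenzenesulfonate
Conditions: TsCl (1.1 equiv), pyridine, CH2Cl2, 0 °C
Reagents that add atoms: 4-methylbenzenesulfonyl chloride Cc1ccc(cc1)S(Cl)(=O)=O
Why: Sulfonylation should discriminate the unhindered primary hydroxyl from the neopentylic secondary one, and the tosylate both keeps this oxygen from trapping the C8 cation in step 6 and prepares the aldehyde of step 7.

Step 6
Reactants: 9 (3E,7R)-7-hydroxy-4-methyl-7-(1,2,2-trimethylcyclopentyl)hept-3-en-1-yl 4-methylbenzenesulfonate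
Product: 12 2-[(1R,4aR,8aR)-2,5,5,8a-tetramethyl-1,4,4a,5,6,7,8,8a-octahydronaphthalen-1-yl]ethyl 4-methylbenzenesulfonate, via triflate 10 (not isolated), via cyclohexyl cation 11 (not isolated)
Conditions: Tf2O (1.1 equiv), 2,6-di-tert-butyl-4-methylpyridine (2.5 equiv), CH2Cl2 (0.01 M), −78 to −30 °C
Reagents that add atoms: none
Why: O-Triflation gives the neopentylic secondary triflate 10, whose ionisation is assisted by antiperiplanar 1,2-shift of the ring CMe2 carbon (C4) from quaternary C10 to C5, so that C4 enters C5 with inversion and ring A appears as the tertiary C10 cation 11. Ring A is thus closed by ring expansion (five to six) and ring B by 6-endo cation–olefin closure of C10 onto C9 of the (E)-alkene, followed by loss of a proton from C7; the closest known reaction types are the Wagner–Meerwein ring enlargement of cyclopentylcarbinyl sulfonates and the second ring closure of a terpenoid polyene cyclisation. C5 is controlled by the carbinol configuration from step 3 (inversion), and C10 and C9 by C5 through a chair transition state with the C5 chain equatorial (trans ring fusion) and by the (E)-geometry of the alkene (equatorial C9 substituent). Because C10 is planar in 11, both epimers of 9 at the former quaternary centre should converge on one product. The step needs migration of C4 in preference to the ring CH2 or the methyl group, which the higher migratory aptitude of the fully substituted carbon and the relief of vicinal quaternary strain should secure, and it needs the alkene to stay untouched until C10 is cationic, which the absence of free acid (hindered pyridine buffer, no free hydroxyl) should secure. Proton loss towards the endocyclic C7=C8 alkene is expected to prevail over the exocyclic and tetrasubstituted isomers.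

Step 7
Reactants: 12 2-[(1R,4aR,8aR)-2,5,5,8a-tetramethyl-1,4,4a,5,6,7,8,8a-octahydronaphthalen-1-yl]ethyl 4-methylbenzenesulfonate
Product: 13 2-[(1R,4aR,8aR)-2,5,5,8a-tetramethyl-1,4,4a,5,6,7,8,8a-octahydronaphthalen-1-yl]acetaldehyde
Conditions: NaHCO3, DMSO, 130 °C, short contact time
Reagents that add atoms: dimethyl sulfoxide CS(C)=O
Why: Kornblum oxidation, in which SN2 displacement of the primary tosylate by the oxygen of DMSO and base-induced collapse of the alkoxysulfonium salt should give the aldehyde without touching the ring alkene or C9.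

Step 8
Reactants: 13 2-[(1R,4aR,8aR)-2,5,5,8a-tetramethyl-1,4,4a,5,6,7,8,8a-octahydronaphthalen-1-yl]acetaldehyde
Product: 14 (2S,3S)-3-methyl-1-[(1R,4aR,8aR)-2,5,5,8a-tetramethyl-1,4,4a,5,6,7,8,8a-octahydronaphthalen-1-yl]pent-4-en-2-ol
Conditions: cis-2-butene, n-BuLi, KOt-Bu, THF, −78 to −45 °C; (+)-Ipc2BOMe [from (−)-α-pinene]; BF3·OEt2; then 13, −78 °C; NaOH, H2O2
Reagents that add atoms: (Z)-crotyldiisopinocampheylborane C/C=C\CB([C@H]1C[C@H]2C[C@@H]([C@@H]1C)C2(C)C)[C@H]1C[C@H]2C[C@@H]([C@@H]1C)C2(C)C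
Why: Brown crotylboration through a chair Zimmerman–Traxler transition state, in which the (Z)-crotyl geometry gives the syn relationship and the isopinocampheyl groups derived from (−)-α-pinene are expected to direct attack to the Re face of the aldehyde, setting (2S,3S) under reagent control.

Step 9
Reactants: 15 pent-1-en-4-yne; 16 2-(chloromethyl)-1,4-dimethoxybenzene
Product: 18 1,4-dimethoxy-2-[(2E)-3-methylhexa-2,5-dien-1-yl]benzene, via alkenylalane 17 (not isolated)
Conditions: 15, Me3Al, Cp2ZrCl2 (cat.), CH2Cl2, 0 °C to rt; then 16, Pd(PPh3)4 (3 mol %), THF, rt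
Reagents that add atoms: trimethylaluminium C[Al](C)C
Why: Negishi carboalumination of the alkyne (the isolated vinyl group is left alone) followed by palladium-catalysed cross-coupling of the alkenylalane with the benzylic chloride proceeds with retention and should give the (E)-trisubstituted alkene.

Step 10
Reactants: 14 (2S,3S)-3-methyl-1-[(1R,4aR,8aR)-2,5,5,8a-tetramethyl-1,4,4a,5,6,7,8,8a-octahydronaphthalen-1-yl]pent-4-en-2-ol; 18 1,4-dimethoxy-2-[(2E)-3-methylhexa-2,5-dien-1-yl]benzene
Product: 19 (2S,3S,4E,7E)-9-(2,5-dimethoxyphenyl)-3,7-dimethyl-1-[(1R,4aR,8aR)-2,5,5,8a-tetramethyl-1,4,4a,5,6,7,8,8a-octahydronaphthalen-1-yl]nona-4,7-dien-2-ol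
Conditions: second-generation Hoveyda–Grubbs catalyst RuCl2(H2IMes)(=CH-C6H4-2-O-i-Pr) (5 mol %), 18 (3 equiv), CH2Cl2, 40 °C
Reagents that add atoms: none
Why: Olefin cross-metathesis joins the two monosubstituted alkenes with loss of ethylene, the trisubstituted alkenes being inert, and the geometry of the new disubstituted alkene is irrelevant because it is hydrogenated next.

Step 11
Reactants: 19 (2S,3S,4E,7E)-9-(2,5-dimethoxyphenyl)-3,7-dimethyl-1-[(1R,4aR,8aR)-2,5,5,8a-tetramethyl-1,4,4a,5,6,7,8,8a-octahydronaphthalen-1-yl]nona-4,7-dien-2-ol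
Product: 20 (2S,3S,7E)-9-(2,5-dimethoxyphenyl)-3,7-dimethyl-1-[(1R,4aR,8aR)-2,5,5,8a-tetramethyl-1,4,4a,5,6,7,8,8a-octahydronaphthalen-1-yl]non-7-en-2-ol
Conditions: H2 (3 atm), RhCl(PPh3)3 (5 mol %), benzene/EtOH, rt
Reagents that add atoms: none
Why: Homogeneous hydrogenation with Wilkinson's catalyst is selective for the 1,2-disubstituted alkene over the two trisubstituted ones.

Step 12
Reactants: 20 (2S,3S,7E)-9-(2,5-dimethoxyphenyl)-3,7-dimethyl-1-[(1R,4aR,8aR)-2,5,5,8a-tetramethyl-1,4,4a,5,6,7,8,8a-octahydronaphthalen-1-yl]non-7-en-2-ol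
Product: 21 sodium (2S,3S,7E)-9-(2,5-dimethoxyphenyl)-3,7-dimethyl-1-[(1R,4aR,8aR)-2,5,5,8a-tetramethyl-1,4,4a,5,6,7,8,8a-octahydronaphthalen-1-yl]non-7-en-2-yl sulfate
Conditions: SO3·pyridine (5 equiv), pyridine, 40 °C; then aq. NaHCO3
Reagents that add atoms: sulfur trioxide–pyridine complex [O-]S(=O)(=O)[n+]1ccccc1; sodium hydrogen carbonate [Na+].OC([O-])=O
Why: O-Sulfation of the only hydroxyl group with the sulfur trioxide–pyridine complex, followed by cation exchange, should give the base-stable sodium alkyl sulfate with both stereocentres untouched.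

Step 13
Reactants: 21 sodium (2S,3S,7E)-9-(2,5-dimethoxyphenyl)-3,7-dimethyl-1-[(1R,4aR,8aR)-2,5,5,8a-tetramethyl-1,4,4a,5,6,7,8,8a-octahydronaphthalen-1-yl]non-7-en-2-yl sulfate
Product: 23 (2S,3S,7E)-9-(2,5-dihydroxyphenyl)-3,7-dimethyl-1-[(1R,4aR,8aR)-2,5,5,8a-tetramethyl-1,4,4a,5,6,7,8,8a-octahydronaphthalen-1-yl]non-7-en-2-yl hydrogen sulfate (target), via quinone 22 (not isolated)
Conditions: (NH4)2Ce(NO3)6 (2.5 equiv), MeCN/H2O, 0 °C, 10 min; then aq. Na2S2O4; then dilute HCl to pH 2 at 0 °C, extraction with n-BuOH, under argon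
Reagents that add atoms: water O
Why: Oxidative demethylation of the 1,4-dimethoxyarene by (NH4)2Ce(NO3)6 gives the benzoquinone, which dithionite reduces to the hydroquinone in the same flask, and brief cold acidification liberates the hydrogen sulfate.

Compound list
1 | 1-(2-methylcyclopent-1-en-1-yl)ethan-1-one | CC(=O)C1=C(C)CCC1 | starting material
2 | lithium 1-(2,2-dimethylcyclopentylidene)ethan-1-olate | CC([O-])=C1CCCC1(C)C.[Li+] | intermediate (not isolated)
3 | 1-(1,2,2-trimethylcyclopentyl)ethan-1-one, racemic | CC(=O)C1(C)CCCC1(C)C | intermediate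
4 | lithium 1-(1,2,2-trimethylcyclopentyl)ethen-1-olate | C=C([O-])C1(C)CCCC1(C)C.[Li+] | intermediate (not isolated)
5 | 1-(1,2,2-trimethylcyclopentyl)pent-4-yn-1-one, racemic | C#CCCC(=O)C1(C)CCCC1(C)C | intermediate
6 | (1R)-1-(1,2,2-trimethylcyclopentyl)pent-4-yn-1-ol, both epimers at the ring quaternary carbon | C#CCC[C@@H](O)C1(C)CCCC1(C)C | intermediate
7 | (E)-alkenyldimethylalane from 6, O-aluminated | C[Al](C)/C=C(\C)CC[C@@H](O[Al](C)C)C1(C)CCCC1(C)C | intermediate (not isolated)
8 | (3E,7R)-4-methyl-7-(1,2,2-trimethylcyclopentyl)hept-3-ene-1,7-diol, both epimers at the ring quaternary carbon | OCC/C=C(\C)CC[C@@H](O)C1(C)CCCC1(C)C | intermediate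
9 | (3E,7R)-7-hydroxy-4-methyl-7-(1,2,2-trimethylcyclopentyl)hept-3-en-1-yl 4-methylbenzenesulfonate, both epimers at the ring quaternary carbon | Cc1ccc(cc1)S(=O)(=O)OCC/C=C(\C)CC[C@@H](O)C1(C)CCCC1(C)C | intermediate
10 | (3E,7R)-4-methyl-7-(1,2,2-trimethylcyclopentyl)-7-(trifluoromethanesulfonyloxy)hept-3-en-1-yl 4-methylbenzenesulfonate | Cc1ccc(cc1)S(=O)(=O)OCC/C=C(\C)CC[C@@H](OS(=O)(=O)C(F)(F)F)C1(C)CCCC1(C)C | intermediate (not isolated)
11 | ring-expanded tertiary cyclohexyl cation (C10 cationic, C5 S), triflate salt | Cc1ccc(cc1)S(=O)(=O)OCC/C=C(\C)CC[C@@H]1C(C)(C)CCC[C+]1C.[O-]S(=O)(=O)C(F)(F)F | intermediate (not isolated)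
12 | 2-[(1R,4aR,8aR)-2,5,5,8a-tetramethyl-1,4,4a,5,6,7,8,8a-octahydronaphthalen-1-yl]ethyl 4-methylbenzenesulfonate | CC1=CC[C@@H]2C(C)(C)CCC[C@@]2(C)[C@@H]1CCOS(=O)(=O)c3ccc(C)cc3 | intermediate
13 | 2-[(1R,4aR,8aR)-2,5,5,8a-tetramethyl-1,4,4a,5,6,7,8,8a-octahydronaphthalen-1-yl]acetaldehyde | CC1=CC[C@@H]2C(C)(C)CCC[C@@]2(C)[C@@H]1CC=O | intermediate
14 | (2S,3S)-3-methyl-1-[(1R,4aR,8aR)-2,5,5,8a-tetramethyl-1,4,4a,5,6,7,8,8a-octahydronaphthalen-1-yl]pent-4-en-2-ol | CC1=CC[C@@H]2C(C)(C)CCC[C@@]2(C)[C@@H]1C[C@H](O)[C@@H](C)C=C | intermediate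
15 | pent-1-en-4-yne | C=CCC#C | starting material
16 | 2-(chloromethyl)-1,4-dimethoxybenzene | COc1ccc(OC)c(CCl)c1 | starting material
17 | dimethyl[(1E)-2-methylpenta-1,4-dien-1-yl]alane | C[Al](C)/C=C(\C)CC=C | intermediate (not isolated)
18 | 1,4-dimethoxy-2-[(2E)-3-methylhexa-2,5-dien-1-yl]benzene | C=CC/C(C)=C/Cc1cc(OC)ccc1OC | intermediate
19 | (2S,3S,4E,7E)-9-(2,5-dimethoxyphenyl)-3,7-dimethyl-1-[(1R,4aR,8aR)-2,5,5,8a-tetramethyl-1,4,4a,5,6,7,8,8a-octahydronaphthalen-1-yl]nona-4,7-dien-2-ol (E drawn at C4, the Z isomer converges in step 11) | CC1=CC[C@@H]2C(C)(C)CCC[C@@]2(C)[C@@H]1C[C@H](O)[C@@H](C)/C=C/C/C(C)=C/Cc3cc(OC)ccc3OC | intermediate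
20 | (2S,3S,7E)-9-(2,5-dimethoxyphenyl)-3,7-dimethyl-1-[(1R,4aR,8aR)-2,5,5,8a-tetramethyl-1,4,4a,5,6,7,8,8a-octahydronaphthalen-1-yl]non-7-en-2-ol | CC1=CC[C@@H]2C(C)(C)CCC[C@@]2(C)[C@@H]1C[C@H](O)[C@@H](C)CCC/C(C)=C/Cc3cc(OC)ccc3OC | intermediate
21 | sodium (2S,3S,7E)-9-(2,5-dimethoxyphenyl)-3,7-dimethyl-1-[(1R,4aR,8aR)-2,5,5,8a-tetramethyl-1,4,4a,5,6,7,8,8a-octahydronaphthalen-1-yl]non-7-en-2-yl sulfate | CC1=CC[C@@H]2C(C)(C)CCC[C@@]2(C)[C@@H]1C[C@H](OS(=O)(=O)[O-])[C@@H](C)CCC/C(C)=C/Cc3cc(OC)ccc3OC.[Na+] | intermediate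
22 | sodium (2S,3S,7E)-9-(3,6-dioxocyclohexa-1,4-dien-1-yl)-3,7-dimethyl-1-[(1R,4aR,8aR)-2,5,5,8a-tetramethyl-1,4,4a,5,6,7,8,8a-octahydronaphthalen-1-yl]non-7-en-2-yl sulfate | CC1=CC[C@@H]2C(C)(C)CCC[C@@]2(C)[C@@H]1C[C@H](OS(=O)(=O)[O-])[C@@H](C)CCC/C(C)=C/CC3=CC(=O)C=CC3=O.[Na+] | intermediate (not isolated)
23 | (2S,3S,7E)-9-(2,5-dihydroxyphenyl)-3,7-dimethyl-1-[(1R,4aR,8aR)-2,5,5,8a-tetramethyl-1,4,4a,5,6,7,8,8a-octahydronaphthalen-1-yl]non-7-en-2-yl hydrogen sulfate | CC1=CC[C@@H]2C(C)(C)CCC[C@@]2(C)[C@@H]1C[C@H](OS(=O)(=O)O)[C@@H](C)CCC/C(C)=C/Cc1cc(O)ccc1O | target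

Total step count: 13. Longest linear sequence: 12 steps (1 → 3 → 5 → 6 → 8 → 9 → 12 → 13 → 14 → 19 → 20 → 21 → 23); step 9 is the one-step side branch.

Steps most likely to fail

Step 6 (key step). The ring-expanded C10 cation may lose a proton before ring B closes, termination may give the exocyclic or tetrasubstituted alkene instead of C7=C8, and the ring CH2 may migrate in the epimer in which C4 is less easily antiperiplanar to the leaving group. The fallback sets out from 6 and comes back at 12, and runs ring expansion and ring closure as separate known reactions. Alkynol 6 is converted into (1R)-1-(1,2,2-trimethylcyclopentyl)pent-4-yn-1-yl methanesulfonate F1 (MsCl, Et3N, CH2Cl2, 0 °C). Buffered hydrolysis (CaCO3, acetone/H2O, 70 °C) effects the same Wagner–Meerwein ring enlargement with capture of the tertiary cation by water and gives (2R)-2-(but-3-yn-1-yl)-1,3,3-trimethylcyclohexan-1-ol F2, which can be freed from mis-rearranged material. Methylalumination and opening of ethylene oxide as in step 4 give (3E)-6-[(1R)-2-hydroxy-2,6,6-trimethylcyclohexyl]-4-methylhex-3-en-1-ol F3, and selective tosylation as in step 5 gives (3E)-6-[(1R)-2-hydroxy-2,6,6-trimethylcyclohexyl]-4-methylhex-3-en-1-yl 4-methylbenzenesulfonate F4. The tertiary alcohol is then ionised under the established conditions for bicyclisation of monocyclic terpenoid alcohols (ClSO3H, 2-nitropropane, −78 °C, or SnCl4, CH2Cl2, −78 °C) to reach 12.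

Step 1. Conjugate addition to the tetrasubstituted enone may be sluggish, and methylation of the hindered enolate next to a quaternary carbon may be incomplete or, after proton transfer, occur on the acetyl side. The fallback sets out from 1 and comes back at 3, and builds the quaternary centre by alkylating a carboxylic acid dianion. Conjugate addition of Me2CuLi with aqueous quench gives 1-(2,2-dimethylcyclopentyl)ethan-1-one F5; haloform degradation (NaOBr, dioxane/H2O) gives 2,2-dimethylcyclopentane-1-carboxylic acid F6; double deprotonation (LiN(i-Pr)2, 2.2 equiv, THF/HMPA) and MeI give 1,2,2-trimethylcyclopentane-1-carboxylic acid F7; MeLi (2.2 equiv, Et2O) converts the acid into methyl ketone 3.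

Step 10 (with step 11). Homodimerisation and slow turnover of the allylically branched alkene may limit the cross-metathesis, and the hydrogenation that follows may not discriminate fully between the disubstituted and the trisubstituted alkenes. The fallback sets out from 14 and comes back at 20, replacing steps 9 to 11, so that no alkene has to be reduced. 14 is silylated (TBSOTf, 2,6-lutidine) to the tert-butyldimethylsilyl ether of 14 F8. Hydroboration–oxidation of the vinyl group (9-BBN; NaOH, H2O2) gives the primary alcohol (3S,4S)-4-silyloxy-3-methyl-5-decalinylpentan-1-ol F9, and I2, PPh3 and imidazole give the corresponding primary iodide F10. Alkylation of 3-lithio-1-(trimethylsilyl)propyne (from 1-(trimethylsilyl)propyne and n-BuLi) gives the chain-extended trimethylsilylalkyne F11, and K2CO3 in MeOH gives the terminal alkyne F12. Me3Al/Cp2ZrCl2, then 16 and Pd(PPh3)4 as in step 9, give the tert-butyldimethylsilyl ether of 20 F13, and n-Bu4NF gives 20.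

Further compounds
F1 | step 6 | (1R)-1-(1,2,2-trimethylcyclopentyl)pent-4-yn-1-yl methanesulfonate | C#CCC[C@@H](OS(C)(=O)=O)C1(C)CCCC1(C)C
F2 | step 6 | (2R)-2-(but-3-yn-1-yl)-1,3,3-trimethylcyclohexan-1-ol (both C1 epimers) | C#CCC[C@@H]1C(C)(C)CCCC1(C)O
F3 | step 6 | (3E)-6-[(1R)-2-hydroxy-2,6,6-trimethylcyclohexyl]-4-methylhex-3-en-1-ol | OCC/C=C(\C)CC[C@@H]1C(C)(C)CCCC1(C)O
F4 | step 6 | (3E)-6-[(1R)-2-hydroxy-2,6,6-trimethylcyclohexyl]-4-methylhex-3-en-1-yl 4-methylbenzenesulfonate | Cc1ccc(cc1)S(=O)(=O)OCC/C=C(\C)CC[C@@H]1C(C)(C)CCCC1(C)O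
F5 | step 1 | 1-(2,2-dimethylcyclopentyl)ethan-1-one | CC(=O)C1CCCC1(C)C
F6 | step 1 | 2,2-dimethylcyclopentane-1-carboxylic acid | OC(=O)C1CCCC1(C)C
F7 | step 1 | 1,2,2-trimethylcyclopentane-1-carboxylic acid | OC(=O)C1(C)CCCC1(C)C
F8 | step 10 | tert-butyldimethylsilyl ether of 14 | CC1=CC[C@@H]2C(C)(C)CCC[C@@]2(C)[C@@H]1C[C@H](O[Si](C)(C)C(C)(C)C)[C@@H](C)C=C
F9 | step 10 | (3S,4S)-4-(tert-butyldimethylsilyloxy)-3-methyl-5-[(1R,4aR,8aR)-2,5,5,8a-tetramethyl-1,4,4a,5,6,7,8,8a-octahydronaphthalen-1-yl]pentan-1-ol | CC1=CC[C@@H]2C(C)(C)CCC[C@@]2(C)[C@@H]1C[C@H](O[Si](C)(C)C(C)(C)C)[C@@H](C)CCO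
F10 | step 10 | primary iodide from F9 | CC1=CC[C@@H]2C(C)(C)CCC[C@@]2(C)[C@@H]1C[C@H](O[Si](C)(C)C(C)(C)C)[C@@H](C)CCI
F11 | step 10 | trimethylsilylalkyne from F10 | CC1=CC[C@@H]2C(C)(C)CCC[C@@]2(C)[C@@H]1C[C@H](O[Si](C)(C)C(C)(C)C)[C@@H](C)CCCC#C[Si](C)(C)C
F12 | step 10 | terminal alkyne from F11 | CC1=CC[C@@H]2C(C)(C)CCC[C@@]2(C)[C@@H]1C[C@H](O[Si](C)(C)C(C)(C)C)[C@@H](C)CCCC#C
F13 | step 10 | tert-butyldimethylsilyl ether of 20 | CC1=CC[C@@H]2C(C)(C)CCC[C@@]2(C)[C@@H]1C[C@H](O[Si](C)(C)C(C)(C)C)[C@@H](C)CCC/C(C)=C/Cc3cc(OC)ccc3OC
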